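**Num­bering used throughout (fixed by the steps):** 1 3,4-dihydroxybenzaldehyde; 2 its bis-silyl ether; 3 (E)-1-methoxy-3-(trimethylsilyloxy)buta-1,3-diene; 4 silylated aldol adduct; 5 dihydropyranone; 6 bromo-dihydropyranone; 7 hydroxyacetone; 8 its silyl ether; 9 phosphonium salt; 10 ylide; 11 Z-configured acid; 12 potassium methyl malonate; 13 acyl imidazole; 14 acylmalonic half ester; 15 β-keto ester; 16 β-methoxy enoate; 17 vinylketene silyl acetal; 18 bromo cycloadduct; 19 protected flavanone; 20 target.

## Analysis of the target

Compound 20 is a flavanone: ring A is fused to the pyranone ring C, and C2 carries a 3,4-dihydroxyphenyl ring B. The only stereocentre is C2 (S). It is benzylic, bound to the ring oxygen and β to the C4 ketone, so base can erase it through retro-oxa-Michael opening to the chalcone, and strong acid can ionise the C2–O bond because ring B is electron rich. Ring A is pentasubstituted and fully differentiated: OH at C5 (hydrogen-bonded to the C4 carbonyl), H at C6, OMe at C7 and a (Z)-4-hydroxy-3-methylbut-2-enyl chain at C8. The chain is a Z-trisubstituted allylic alcohol, so its geometry must be built deliberately, and it is prone to allylic ionisation under acid. The catechol is sensitive to oxidation, which together with the base-labile flavanone calls for one protecting-group family removed under neutral conditions. The difficulty is the combination of ring A regiochemistry (telling O5 from O7 and C6 from C8 on a phloroglucinol-type ring) with control of C2. The strategy rests on one mapping: C4a and C8a are the α- and β-carbons of the enone of a 2-aryl-2,3-dihydropyran-4-one, and C5–C8 with their O, H, OMe and alkyl substituents are the four carbons of a 1,3-dioxygenated diene carrying the side chain at its terminus.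

## Retrosynthetic reasoning

**20 ⇒ 19.** Only the three O–Si bonds are cut. Silyl ethers on the catechol and the allylic alcohol can all be removed by fluoride in a single non-basic step, so the last operation cannot open the flavanone or scramble C2. The 5-OH is left free in 19 because its hydrogen bond to the ketone makes protection unnecessary.

**19 ⇒ 6 + 17 (key disconnection).** The bonds C8–C8a and C5–C4a are cut, which removes ring A as a four-carbon diene and leaves ring C intact with its stereocentre. Cutting here means that the substitution pattern of ring A is written into the diene 17 (the acetal carbon becomes C5–OH, the methoxy carbon becomes C7, the substituted terminus becomes C8) instead of having to be imposed on an existing arene. The bromine at C5 of 6 marks the carbon that becomes C4a and supplies the leaving group, so that the adduct aromatises by elimination across C4a–C8a and loss of the acetal methoxy group, without an oxidant. The forward reaction must make a weakly electrophilic β-alkoxy enone accept the diene in one orientation and then aromatise without touching C2.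

**6 ⇒ 5 ⇒ 2 + 3, and 2 ⇒ 1.** The C5–Br bond is removed first; a vinylogous ester is halogenated at that carbon by simple electrophilic substitution. The pyranone 5 is then opened across O1–C6 and C2–C3 into aldehyde 2 and diene 3. This is the hetero-Diels–Alder disconnection, and it places the only stereocentre in a catalytic asymmetric step on small molecules. Aldehyde 2 is the bis-silyl ether of 1.

**17 ⇒ 16 ⇒ 15.** The silyl acetal 17 is the O-silylated γ-dienolate of ester 16, and 16 is the methyl enol ether of β-keto ester 15. The side-chain oxygen carries a tert-butyldiphenylsilyl group rather than the dimethyl analogue so that it survives the acid used for the enol ether and still leaves with fluoride at the end.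

**15 ⇒ 11 + 12.** The bond between the ketone carbon and the α-CH2 is cut, giving acid 11 and the malonate half-ester 12. This two-carbon homologation runs under nearly neutral conditions. It is preferred to alkylating a preformed keto ester with a Z-allylic electrophile, because that electrophile would itself need a longer stereocontrolled synthesis.

**11 ⇒ 8 + 9 (via 10), and 8 ⇒ 7.** The trisubstituted C=C bond is cut by a Wittig disconnection into the α-silyloxy ketone 8 and the ylide 10 generated from salt 9. α-Oxygenated methyl ketones are the one ketone class that gives Z-trisubstituted alkenes reliably in this reaction, so the geometry and the whole acid are reached in one step. Ketone 8 is the silyl ether of 7.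

## Alternatives that were turned down

**Alternative 1: ring A by Danheiser benzannulation.** Ring A is cut at C8a–C8, C7–C6 and C8a–C4a into 3-ethoxycyclobut-2-en-1-one A2 and the methoxyalkyne (Z)-tert-butyl[(6-methoxy-2-methylhex-2-en-5-ynyl)oxy]dimethylsilane A3.
- Forward step: on heating, A2 opens to a vinylketene, which adds A3 in a [2+2] sense. A second four-electron opening and a six-electron closure then give the phenol 5-ethoxy-3-methoxy-2-[(Z)-4-(tert-butyldimethylsilyloxy)-3-methylbut-2-enyl]phenol A1.
- For: this is an established reaction class, and the mechanism fixes four contiguous substituents of A1 with the free phenol next to the side chain. On precedent for the ring-forming event it is stronger than the chosen route.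
- Against: A1 contains neither ring C nor C2. From A1 one still needs acylation at C4a, attachment of the three-carbon unit with ring B, and an enantioselective oxa-Michael ring closure of the open-chain enone, which is reversible and hard to render selective. The ethyl ether at O5 of A1 must then be cleaved beside the methyl ether at O7 with Lewis acids that threaten the allylic alcohol. The CH2 group of A3 is both propargylic and allylic and may isomerise at benzannulation temperatures.
- Comparison: the chosen route gives up the precedent but has C2 settled before ring A exists, delivers ring A with O5 free and O7 methylated, and ends in one deprotection, in clearly fewer steps than a route through A1.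

**Alternative 2: ring C by o-quinone methide and styrene [4+2].** Ring C is cut at C3–C4 and O1–C2 into the salicylaldehyde 2-hydroxy-4-methoxy-6-(tert-butyldimethylsilyloxy)-3-[(Z)-4-(tert-butyldimethylsilyloxy)-3-methylbut-2-enyl]benzaldehyde A5 and 3,4-bis(tert-butyldimethylsilyloxy)styrene A6.
- Forward step: A5, an orthoester and a confined chiral Brønsted acid generate a 4-methoxy o-quinone methide cation, which adds A6 and closes ring C to the silyl-protected (2S)-2,4-cis-4-methoxyflavan A4.
- For: in A4 the C2 stereocentre and both new bonds of ring C come from one catalytic asymmetric event on the complete skeleton. On that point it is as strong as the hetero-Diels–Alder step of the chosen route.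
- Against: A5 is a hexasubstituted benzene, so the whole regiochemical problem of ring A moves into its preparation. Its formyl group is flanked by OH and a silyloxy group, which crowds the ion pair that must sit in the catalyst pocket. A6 is a para-silyloxystyrene that polymerises readily under strong acid. In A4, C4 carries a methyl ether and a stereocentre that the target does not need, so A4 requires hydrolysis and oxidation at C4 before the final deprotection.
- Comparison: the chosen route obtains the ring A pattern from the diene rather than from an arene synthesis, makes no superfluous stereocentre of the kind present in A4 and has a one-step end game.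

**Alternative 3: ring C by intramolecular Friedel–Crafts acylation.** The C4–C4a bond is cut, giving (S)-3-(3,4-diacetoxyphenyl)-3-{5-(tert-butyldimethylsilyloxy)-3-methoxy-2-[(Z)-4-(tert-butyldimethylsilyloxy)-3-methylbut-2-enyl]phenoxy}propanoic acid A8.
- Forward step: activation of A8 as a mixed anhydride acylates C4a and gives the protected (2S)-flavanone A7, which carries silyl ethers on ring A and on the side chain and acetates on ring B.
- For: the closure that leads to A7 is a well-known type for chroman-4-ones, C2 is in place beforehand, and the plan is convergent. On precedent for the key bond it is stronger than the chosen route.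
- Against: A8 requires the O1–C2 bond to be made by stereospecific substitution at a benzylic carbinol with a hindered, ortho-disubstituted phenol, where partial ionisation erodes the configuration. Once activated, A8 can lose its aryloxy group by β-elimination instead of cyclising. The trisubstituted alkene and the allylic silyl ether must survive strongly acidic acylating conditions. Ring B needs acetates to stay unreactive, so A7 has to pass through a second deprotection that the flavanone or the allylic alcohol may not tolerate. The ring A phenol inside A8 must still be built regioselectively.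
- Comparison: the chosen route builds ring A in the same step that joins the halves, exposes no acid-sensitive group to acylium chemistry and uses one protecting-group family, whereas A7 needs two.

Key step: step 9

Assumption: the (S)-BINOL/Ti(OiPr)4 catalyst is taken to direct the diene to the Si face of aldehyde 2, the face that leads to (S)-5; if the first run shows the opposite sense, (R)-BINOL is used and nothing else changes.

## Route

Step 1
Reactants: 1 3,4-dihydroxybenzaldehyde
Product: 2 3,4-bis(tert-butyldimethylsilyloxy)benzaldehyde
Conditions: TBSCl (2.4 equiv), imidazole (5 equiv), DMF, 0 °C → rt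
Reagents that add atoms: tert-butyldimethylsilyl chloride, CC(C)(C)[Si](C)(C)Cl
Why: Imidazole-promoted silylation of both phenols; the silyl ethers protect the catechol from oxidation and from chelating Lewis acids and leave with fluoride at the end.

Step 2
Reactants: 2 3,4-bis(tert-butyldimethylsilyloxy)benzaldehyde; 3 (E)-1-methoxy-3-(trimethylsilyloxy)buta-1,3-diene
Product: 5 (S)-2-[3,4-bis(tert-butyldimethylsilyloxy)phenyl]-2,3-dihydro-4H-pyran-4-one, via silylated aldol adduct 4 (not isolated)
Conditions: Ti(OiPr)4 (10 mol%), (S)-BINOL (20 mol%), 4 Å MS, Et2O, −20 °C; then CF3CO2H, CH2Cl2, 0 °C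
Reagents that add atoms: none
Why: Catalytic asymmetric hetero-Diels–Alder reaction in its stepwise form (Mukaiyama aldol addition, then acid-induced 6-endo oxa-Michael closure with loss of methanol); the chiral Lewis acid formed from Ti(OiPr)4 and BINOL binds the aldehyde and the diene terminus should add to the Si face, which sets C2 as S.

Step 3
Reactants: 5 (S)-2-[3,4-bis(tert-butyldimethylsilyloxy)phenyl]-2,3-dihydro-4H-pyran-4-one
Product: 6 (S)-5-bromo-2-[3,4-bis(tert-butyldimethylsilyloxy)phenyl]-2,3-dihydro-4H-pyran-4-one
Conditions: NBS (1.05 equiv), pyridine (0.2 equiv), CH2Cl2, 0 °C, dark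
Reagents that add atoms: N-bromosuccinimide, O=C1CCC(=O)N1Br
Why: Electrophilic α-halogenation of a vinylogous ester: the enol ether carbon C5 attacks bromine and the oxocarbenium ion loses the C5 proton to restore the enone; the enol ether is much more nucleophilic than the silyloxy arene, and working in the dark avoids radical bromination at C2.

Step 4
Reactants: 7 hydroxyacetone
Product: 8 1-(tert-butyldiphenylsilyloxy)propan-2-one
Conditions: TBDPSCl (1.05 equiv), imidazole (2 equiv), CH2Cl2, 0 °C → rt
Reagents that add atoms: tert-butyldiphenylsilyl chloride, CC(C)(C)[Si](Cl)(c1ccccc1)c1ccccc1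
Why: Routine silylation of a primary alcohol; the diphenyl-substituted silyl group is chosen because it tolerates the acid of step 7.

Step 5
Reactants: 8 1-(tert-butyldiphenylsilyloxy)propan-2-one; 9 (3-carboxypropyl)triphenylphosphonium bromide
Product: 11 (Z)-6-(tert-butyldiphenylsilyloxy)-5-methylhex-4-enoic acid, via ylide carboxylate 10 (not isolated)
Conditions: 9, NaN(SiMe3)2 (2.1 equiv), THF, 0 °C; then 8, −78 °C → rt; 1 M HCl work-up
Reagents that add atoms: none
Why: Wittig reaction of an α-silyloxy methyl ketone with a non-stabilised, lithium-free ylide; α-oxygenated ketones are known to give the trisubstituted alkene with the CH2O group cis to the new chain, here the Z isomer, and any E isomer should be separable at the acid or ester stage.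

Step 6
Reactants: 11 (Z)-6-(tert-butyldiphenylsilyloxy)-5-methylhex-4-enoic acid; 12 potassium methyl malonate
Product: 15 methyl (Z)-8-(tert-butyldiphenylsilyloxy)-7-methyl-3-oxooct-6-enoate, via acyl imidazole 13 (not isolated), via acylmalonic half ester 14 (not isolated)
Conditions: CDI (1.2 equiv), THF, rt; then 12 (2 equiv), MgCl2 (2.5 equiv), Et3N (3 equiv), MeCN, rt → 40 °C; 1 M HCl work-up
Reagents that add atoms: none
Why: Acyl imidazole formation followed by decarboxylative Claisen condensation with the enolate generated from 12 by MgCl2 and Et3N gives the β-keto ester under nearly neutral conditions that leave the Z-alkene and the silyl ether alone.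

Step 7
Reactants: 15 methyl (Z)-8-(tert-butyldiphenylsilyloxy)-7-methyl-3-oxooct-6-enoate
Product: 16 methyl (2E,6Z)-8-(tert-butyldiphenylsilyloxy)-3-methoxy-7-methylocta-2,6-dienoate
Conditions: HC(OMe)3 (5 equiv), H2SO4 (2 mol%), MeOH, rt
Reagents that add atoms: trimethyl orthoformate, COC(OC)OC; methanol, CO
Why: Acid-catalysed ketalisation with the orthoester as water scavenger, then loss of methanol to the conjugated enol ether; the favoured E isomer places C4 syn to the ester carbonyl as the next step requires, and the tert-butyldiphenylsilyl ether should survive catalytic acid in methanol.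

Step 8
Reactants: 16 methyl (2E,6Z)-8-(tert-butyldiphenylsilyloxy)-3-methoxy-7-methylocta-2,6-dienoate
Product: 17 (6Z)-8-(tert-butyldiphenylsilyloxy)-1,3-dimethoxy-7-methyl-1-(trimethylsilyloxy)octa-1,3,6-triene (drawn 1Z,3Z; used crude as the isomer mixture formed)
Conditions: LiN(iPr)2 (1.1 equiv), THF, −78 °C; TMSCl (1.3 equiv), −78 → 0 °C; pentane, filtration under Ar
Reagents that add atoms: chlorotrimethylsilane, C[Si](C)(C)Cl
Why: Kinetic γ-deprotonation of the (E)-β-methoxy enoate, directed by the syn ester carbonyl, and O-silylation of the dienolate is the standard entry to 1,3-dialkoxy-1-silyloxydienes; the geometry of the acetal and enol ether double bonds is not controlled and is not needed.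

Step 9
Reactants: 6 (S)-5-bromo-2-[3,4-bis(tert-butyldimethylsilyloxy)phenyl]-2,3-dihydro-4H-pyran-4-one; 17 (6Z)-8-(tert-butyldiphenylsilyloxy)-1,3-dimethoxy-7-methyl-1-(trimethylsilyloxy)octa-1,3,6-triene
Product: 19 (S)-2-[3,4-bis(tert-butyldimethylsilyloxy)phenyl]-8-[(Z)-4-(tert-butyldiphenylsilyloxy)-3-methylbut-2-enyl]-5-hydroxy-7-methoxychroman-4-one, via bromo cycloadduct 18 (not isolated)
Conditions: 17 (2.5 equiv), TMSOTf (0.2 equiv), 2,6-di-tert-butyl-4-methylpyridine (0.3 equiv), CH2Cl2, −78 → −20 °C; then Et3N (5 equiv), −20 °C → rt; SiO2
Reagents that add atoms: none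
Why: Proposed new method: the silyl triflate activates the carbonyl of 6 as a 4-silyloxy oxocarbenium ion, and the most nucleophilic carbon of 17, the terminus that carries the side chain, adds to C6 of the pyranone (C8a of the flavanone), the only electrophilic carbon of the bromo-enone. The resulting α-bromo silyl enol ether then attacks the silyloxy(methoxy)carbenium ion left from the ketene acetal through C5 (C4a), a 6-(enolexo)-exo-trig closure that completes a stepwise [4+2] addition to 18 and returns the silyl triflate; a concerted, asynchronous Diels–Alder addition would give the same adduct in the same orientation. In 18, loss of methoxytrimethylsilane from the acetal carbon unmasks the C5 carbonyl, Et3N removes HBr across C4a–C8a, and tautomerisation gives the hydrogen-bonded 5-hydroxy-7-methoxy ring A. Because the hydrogen at C8a is not acidic, this dehydrobromination is an E2 process rather than the E1cB process of the quinone series; the anti arrangement of bromine and hydrogen that it needs can come from the stepwise closure or from epimerisation at the doubly activated C4a by reversible transfer of bromine to bromide. The closest known reactions are the regiospecific cycloaddition–aromatisation of 1,3-dialkoxy-1-silyloxydienes with halogenated quinones and the Lewis-acid Mukaiyama–Michael addition of silyl enol ethers and ketene acetals to 2-aryl-2,3-dihydropyran-4-ones; neither has been used to close an arene on a bromo-dihydropyranone. No stereocentre remains from this step: the centres of 18 at C4a, C5, C8 and C8a are all lost on aromatisation, and C2 is not involved in either new bond. The selectivity needed is regiochemical (side chain next to the ring oxygen, hydroxyl next to the carbonyl); it is secured by the polarity match of the nucleophilic diene terminus with the enone β-carbon and by the bromine, which marks C4a as the partner of the acetal carbon and provides the leaving group. The hindered pyridine and low temperature should keep the acid-labile diene alive, and a tertiary amine instead of an alkoxide in the elimination is meant to prevent retro-oxa-Michael opening at C2.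

Step 10
Reactants: 19 (S)-2-[3,4-bis(tert-butyldimethylsilyloxy)phenyl]-8-[(Z)-4-(tert-butyldiphenylsilyloxy)-3-methylbut-2-enyl]-5-hydroxy-7-methoxychroman-4-one
Product: 20 (S)-2-(3,4-dihydroxyphenyl)-5-hydroxy-8-[(Z)-4-hydroxy-3-methylbut-2-enyl]-7-methoxychroman-4-one
Conditions: HF·pyridine (excess), pyridine, THF, 0 °C → rt
Reagents that add atoms: none
Why: Fluoride cleavage of the two aryl silyl ethers and the primary silyl ether under buffered, non-basic conditions, which should avoid chalcone formation and so keep C2; the allylic alcohol and the chelated phenol are inert to the reagent.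

## Compound list

1 | 3,4-dihydroxybenzaldehyde | O=Cc1ccc(O)c(O)c1 | starting material
2 | 3,4-bis(tert-butyldimethylsilyloxy)benzaldehyde | O=Cc1ccc(O[Si](C)(C)C(C)(C)C)c(O[Si](C)(C)C(C)(C)C)c1 | intermediate
3 | (E)-1-methoxy-3-(trimethylsilyloxy)buta-1,3-diene | CO/C=C/C(=C)O[Si](C)(C)C | starting material
4 | (S,E)-5-[3,4-bis(tert-butyldimethylsilyloxy)phenyl]-1-methoxy-5-(trimethylsilyloxy)pent-1-en-3-one | CO/C=C/C(=O)C[C@H](O[Si](C)(C)C)c1ccc(O[Si](C)(C)C(C)(C)C)c(O[Si](C)(C)C(C)(C)C)c1 | intermediate (not isolated)
5 | (S)-2-[3,4-bis(tert-butyldimethylsilyloxy)phenyl]-2,3-dihydro-4H-pyran-4-one | O=C1C[C@@H](c2ccc(O[Si](C)(C)C(C)(C)C)c(O[Si](C)(C)C(C)(C)C)c2)OC=C1 | intermediate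
6 | (S)-5-bromo-2-[3,4-bis(tert-butyldimethylsilyloxy)phenyl]-2,3-dihydro-4H-pyran-4-one | O=C1C[C@@H](c2ccc(O[Si](C)(C)C(C)(C)C)c(O[Si](C)(C)C(C)(C)C)c2)OC=C1Br | intermediate
7 | hydroxyacetone | CC(=O)CO | starting material
8 | 1-(tert-butyldiphenylsilyloxy)propan-2-one | CC(=O)CO[Si](c1ccccc1)(c1ccccc1)C(C)(C)C | intermediate
9 | (3-carboxypropyl)triphenylphosphonium bromide | OC(=O)CCC[P+](c1ccccc1)(c1ccccc1)c1ccccc1.[Br-] | starting material
10 | sodium 4-(triphenylphosphoranylidene)butanoate | [Na+].[O-]C(=O)CCC=P(c1ccccc1)(c1ccccc1)c1ccccc1 | intermediate (not isolated)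
11 | (Z)-6-(tert-butyldiphenylsilyloxy)-5-methylhex-4-enoic acid | OC(=O)CC/C=C(/C)CO[Si](c1ccccc1)(c1ccccc1)C(C)(C)C | intermediate
12 | potassium methyl malonate | COC(=O)CC(=O)[O-].[K+] | starting material
13 | (Z)-6-(tert-butyldiphenylsilyloxy)-1-(imidazol-1-yl)-5-methylhex-4-en-1-one | O=C(CC/C=C(/C)CO[Si](c1ccccc1)(c1ccccc1)C(C)(C)C)n1ccnc1 | intermediate (not isolated)
14 | (Z)-8-(tert-butyldiphenylsilyloxy)-2-(methoxycarbonyl)-7-methyl-3-oxooct-6-enoic acid | COC(=O)C(C(=O)O)C(=O)CC/C=C(/C)CO[Si](c1ccccc1)(c1ccccc1)C(C)(C)C | intermediate (not isolated)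
15 | methyl (Z)-8-(tert-butyldiphenylsilyloxy)-7-methyl-3-oxooct-6-enoate | COC(=O)CC(=O)CC/C=C(/C)CO[Si](c1ccccc1)(c1ccccc1)C(C)(C)C | intermediate
16 | methyl (2E,6Z)-8-(tert-butyldiphenylsilyloxy)-3-methoxy-7-methylocta-2,6-dienoate | COC(=O)/C=C(/OC)CC/C=C(/C)CO[Si](c1ccccc1)(c1ccccc1)C(C)(C)C | intermediate
17 | (6Z)-8-(tert-butyldiphenylsilyloxy)-1,3-dimethoxy-7-methyl-1-(trimethylsilyloxy)octa-1,3,6-triene (drawn 1Z,3Z) | CO/C(O[Si](C)(C)C)=C/C(OC)=C/C/C=C(/C)CO[Si](c1ccccc1)(c1ccccc1)C(C)(C)C | intermediate
18 | (2S)-4a-bromo-2-[3,4-bis(tert-butyldimethylsilyloxy)phenyl]-8-[(Z)-4-(tert-butyldiphenylsilyloxy)-3-methylbut-2-enyl]-5,7-dimethoxy-5-(trimethylsilyloxy)-2,3,4a,5,8,8a-hexahydro-4H-chromen-4-one (other centres undefined) | COC1(O[Si](C)(C)C)C=C(OC)C(C/C=C(/C)CO[Si](c2ccccc2)(c2ccccc2)C(C)(C)C)C2O[C@H](c3ccc(O[Si](C)(C)C(C)(C)C)c(O[Si](C)(C)C(C)(C)C)c3)CC(=O)C12Br | intermediate (not isolated)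
19 | (S)-2-[3,4-bis(tert-butyldimethylsilyloxy)phenyl]-8-[(Z)-4-(tert-butyldiphenylsilyloxy)-3-methylbut-2-enyl]-5-hydroxy-7-methoxychroman-4-one | COc1cc(O)c2c(c1C/C=C(/C)CO[Si](c3ccccc3)(c4ccccc4)C(C)(C)C)O[C@H](c5ccc(O[Si](C)(C)C(C)(C)C)c(O[Si](C)(C)C(C)(C)C)c5)CC2=O | intermediate
20 | (S)-2-(3,4-dihydroxyphenyl)-5-hydroxy-8-[(Z)-4-hydroxy-3-methylbut-2-enyl]-7-methoxychroman-4-one | COc1cc(O)c2c(c1C/C=C(/C)CO)O[C@H](c1ccc(O)c(O)c1)CC2=O | target

## Step count and risk

Total: 10 steps. Longest linear sequence: 7 steps (steps 4–10, 7 → 8 → 11 → 15 → 16 → 17 → 19 → 20); the dihydropyranone branch (steps 1–3) joins at step 9.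

**Step 9 (key step, proposed new method).**
- The β-alkoxy enone may be too weak an electrophile, so that 17 is consumed by protodesilylation before it adds.
- The sequence may stop after the conjugate addition, without the Claisen-type closure.
- The dehydrobromination may stall, because the hydrogen at C8a is not acidic and a cis ring fusion offers no anti-periplanar hydrogen.
- Lewis acid may ionise the benzylic C2–O bond, or the amine may trigger retro-oxa-Michael opening, with loss of enantiopurity.
- Bromine may be lost reductively from the α-bromo dicarbonyl stage, followed by β-elimination of the ring oxygen.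

Fallback, built from known reaction types, from 5 and 17 back to 19: the bromine is introduced after ring closure instead of before. Mukaiyama–Michael addition of 17 to the unbrominated enone 5 (TMSOTf, CH2Cl2, −78 °C, aqueous work-up) should give methyl (2E,6Z)-4-{(6S)-6-[3,4-bis(tert-butyldimethylsilyloxy)phenyl]-4-oxotetrahydro-2H-pyran-2-yl}-8-(tert-butyldiphenylsilyloxy)-3-methoxy-7-methylocta-2,6-dienoate F1. Dieckmann condensation (LiN(SiMe3)2, THF, −78 → 0 °C) would close ring A to (2S)-2-[3,4-bis(tert-butyldimethylsilyloxy)phenyl]-8-[(Z)-4-(tert-butyldiphenylsilyloxy)-3-methylbut-2-enyl]-7-methoxy-2,3,8,8a-tetrahydro-4H-chromene-4,5(4aH)-dione F2. NBS would brominate the doubly activated C4a of the planar enol to the 4a-bromo dione (2S)-4a-bromo-2-[3,4-bis(tert-butyldimethylsilyloxy)phenyl]-8-[(Z)-4-(tert-butyldiphenylsilyloxy)-3-methylbut-2-enyl]-7-methoxy-2,3,8,8a-tetrahydro-4H-chromene-4,5(4aH)-dione F3. Both C4a epimers are accessible from the enol, and they can interconvert by reversible bromine transfer, so the one with bromine anti to the C8a hydrogen is available. Et3N would then remove HBr across C4a–C8a, after which enolisation gives 19.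

**Step 5.** The basic ylide may enolise ketone 8 instead of adding, and the carboxylate-bearing ylide may give lower Z selectivity than simple ylides. Fallback by a stereospecific route: it replaces compounds 7 to 10, sets out from commercial prop-2-yn-1-ol (which has no number in the route) and comes back at 11. Copper-catalysed anti-carbomagnesiation (MeMgBr, CuI, then I2) gives (Z)-3-iodo-2-methylprop-2-en-1-ol F4. Silylation (TBDPSCl, imidazole) gives (Z)-tert-butyl[(3-iodo-2-methylprop-2-enyl)oxy]diphenylsilane F5. Negishi coupling with BrZnCH2CH2CO2Et and Pd(PPh3)4 proceeds with retention to ethyl (Z)-6-(tert-butyldiphenylsilyloxy)-5-methylhex-4-enoate F6. Saponification with LiOH gives 11.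

**Step 2.** The electron-rich aldehyde may react slowly and with lower facial selectivity than simple aryl aldehydes, the sense of induction may be opposite to that assumed, and the acid cyclisation may erode the configuration through benzylic ionisation. Fallback from 2 back to 5 by reagent control: boron aldol reaction of 2 with the enolate of (E)-4-methoxybut-3-en-2-one formed with Ipc2BCl and iPr2NEt (the antipode that attacks the Si face) gives (S,E)-5-[3,4-bis(tert-butyldimethylsilyloxy)phenyl]-5-hydroxy-1-methoxypent-1-en-3-one F7, which is cyclised to 5 with CF3CO2H.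

**Step 7.** Acidic methanol may cleave the allylic silyl ether, or the ketal may fail to lose methanol completely. Fallback from 15 directly to 16 by a different mechanism, without acid: O-alkylation of the enolate formed with K2CO3 by a hard methylating agent (Me2SO4, DMF). It makes no new compound.

## Further compounds

F1 | step 9 | methyl (2E,6Z)-4-{(6S)-6-[3,4-bis(tert-butyldimethylsilyloxy)phenyl]-4-oxotetrahydro-2H-pyran-2-yl}-8-(tert-butyldiphenylsilyloxy)-3-methoxy-7-methylocta-2,6-dienoate | COC(=O)/C=C(/OC)C(C/C=C(/C)CO[Si](c1ccccc1)(c1ccccc1)C(C)(C)C)C1CC(=O)C[C@@H](c2ccc(O[Si](C)(C)C(C)(C)C)c(O[Si](C)(C)C(C)(C)C)c2)O1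
F2 | step 9 | (2S)-2-[3,4-bis(tert-butyldimethylsilyloxy)phenyl]-8-[(Z)-4-(tert-butyldiphenylsilyloxy)-3-methylbut-2-enyl]-7-methoxy-2,3,8,8a-tetrahydro-4H-chromene-4,5(4aH)-dione | COC1=CC(=O)C2C(=O)C[C@@H](c3ccc(O[Si](C)(C)C(C)(C)C)c(O[Si](C)(C)C(C)(C)C)c3)OC2C1C/C=C(/C)CO[Si](c1ccccc1)(c1ccccc1)C(C)(C)C
F3 | step 9 | (2S)-4a-bromo-2-[3,4-bis(tert-butyldimethylsilyloxy)phenyl]-8-[(Z)-4-(tert-butyldiphenylsilyloxy)-3-methylbut-2-enyl]-7-methoxy-2,3,8,8a-tetrahydro-4H-chromene-4,5(4aH)-dione | COC1=CC(=O)C2(Br)C(=O)C[C@@H](c3ccc(O[Si](C)(C)C(C)(C)C)c(O[Si](C)(C)C(C)(C)C)c3)OC2C1C/C=C(/C)CO[Si](c1ccccc1)(c1ccccc1)C(C)(C)C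
F4 | step 5 | (Z)-3-iodo-2-methylprop-2-en-1-ol | OC/C(C)=C\I
F5 | step 5 | (Z)-tert-butyl[(3-iodo-2-methylprop-2-enyl)oxy]diphenylsilane | C/C(=C/I)CO[Si](c1ccccc1)(c1ccccc1)C(C)(C)C
F6 | step 5 | ethyl (Z)-6-(tert-butyldiphenylsilyloxy)-5-methylhex-4-enoate | CCOC(=O)CC/C=C(/C)CO[Si](c1ccccc1)(c1ccccc1)C(C)(C)C
F7 | step 2 | (S,E)-5-[3,4-bis(tert-butyldimethylsilyloxy)phenyl]-5-hydroxy-1-methoxypent-1-en-3-one | CO/C=C/C(=O)C[C@H](O)c1ccc(O[Si](C)(C)C(C)(C)C)c(O[Si](C)(C)C(C)(C)C)c1
F0 | step 7 | none | none
A1 | alternative 1 | 5-ethoxy-3-methoxy-2-[(Z)-4-(tert-butyldimethylsilyloxy)-3-methylbut-2-enyl]phenol | CCOc1cc(OC)c(C/C=C(/C)CO[Si](C)(C)C(C)(C)C)c(O)c1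
A2 | alternative 1 | 3-ethoxycyclobut-2-en-1-one | CCOC1=CC(=O)C1
A3 | alternative 1 | (Z)-tert-butyl[(6-methoxy-2-methylhex-2-en-5-ynyl)oxy]dimethylsilane | COC#CC/C=C(/C)CO[Si](C)(C)C(C)(C)C
A4 | alternative 2 | silyl-protected (2S)-2,4-cis-4-methoxyflavan | COc1cc(O[Si](C)(C)C(C)(C)C)c2c(c1C/C=C(/C)CO[Si](C)(C)C(C)(C)C)O[C@H](c1ccc(O[Si](C)(C)C(C)(C)C)c(O[Si](C)(C)C(C)(C)C)c1)C[C@@H]2OC
A5 | alternative 2 | 2-hydroxy-4-methoxy-6-(tert-butyldimethylsilyloxy)-3-[(Z)-4-(tert-butyldimethylsilyloxy)-3-methylbut-2-enyl]benzaldehyde | COc1cc(O[Si](C)(C)C(C)(C)C)c(C=O)c(O)c1C/C=C(/C)CO[Si](C)(C)C(C)(C)C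
A6 | alternative 2 | 3,4-bis(tert-butyldimethylsilyloxy)styrene | C=Cc1ccc(O[Si](C)(C)C(C)(C)C)c(O[Si](C)(C)C(C)(C)C)c1
A7 | alternative 3 | protected (2S)-flavanone with diacetoxyphenyl ring B | COc1cc(O[Si](C)(C)C(C)(C)C)c2c(c1C/C=C(/C)CO[Si](C)(C)C(C)(C)C)O[C@H](c1ccc(OC(C)=O)c(OC(C)=O)c1)CC2=O
A8 | alternative 3 | (S)-3-(3,4-diacetoxyphenyl)-3-{5-(tert-butyldimethylsilyloxy)-3-methoxy-2-[(Z)-4-(tert-butyldimethylsilyloxy)-3-methylbut-2-enyl]phenoxy}propanoic acid | COc1cc(O[Si](C)(C)C(C)(C)C)cc(O[C@@H](CC(=O)O)c2ccc(OC(C)=O)c(OC(C)=O)c2)c1C/C=C(/C)CO[Si](C)(C)C(C)(C)C
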